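Ring A of the eudesmane core (C1–C2–C3–C4–C5–C10) is disconnected at C2–C3 and C4–C5. The key step is a tandem Michael addition/intramolecular Horner–Wadsworth–Emmons annulation: the acetyl-methyl enolate of a carvone-derived 2-acetyl-2-methylcyclohexanone adds to trimethyl 2-phosphonoacrylate, and the resulting phosphonate carbanion olefinates the ring ketone, inserting C3–C4(–C15) between C2 and C5 in one operation. It exploits the 1,3-relation, across quaternary C10, of the oxygenated C1 and the ring-fusion carbon C5, both carbonyls in the precursor. The resulting C4=C5 enoate then delivers O4, H5 and O6 (dienolate hydroxylation, O4-tethered hydrosilylation) before the triol is closed to the orthocinnamate cage.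

Key step: step 4

Remark on the chemistry: eudesmane numbering is used for all bicyclic compounds (ring A = C-1 to C-5 and C-10; ring B = C-5 to C-10; C-14 = methyl on C-10; C-15 = carbon on C-4; isopropyl on C-7), "syn/anti" refer to the face carrying the C-14 methyl, and compounds 1, 6 and 17 are taken as purchasable.

Step 1
Reactants: 1 (R)-(−)-carvone
Product: 2 (5R)-2-methyl-5-(propan-2-yl)cyclohex-2-en-1-one
Conditions: H2 (1 atm), RhCl(PPh3)3 (cat.), benzene, 23 °C
Reagents that add atoms: none
Why: Homogeneous hydrogenation with RhCl(PPh3)3 should reduce the unhindered 1,1-disubstituted isopropenyl alkene much faster than the trisubstituted conjugated one, so the enone needed next and the existing stereocentre are kept.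

Step 2
Reactants: 2 (5R)-2-methyl-5-(propan-2-yl)cyclohex-2-en-1-one
Product: 4 (2R,5R)-2-(1-hydroxyethyl)-2-methyl-5-(propan-2-yl)cyclohexan-1-one (both carbinol epimers), via lithium enolate 3 (not isolated)
Conditions: LiBH(s-Bu)3, THF, −78 °C; then CH3CHO, −78 °C; AcOH quench
Reagents that add atoms: acetaldehyde CC=O
Why: Conjugate hydride reduction gives the tetrasubstituted enolate regiospecifically, and its aldol addition (reductive aldol reaction) should occur at C-2 from the axial direction of the half-chair with equatorial isopropyl, placing the new C–C bond cis and the methyl trans to the isopropyl group (the sense seen in annulations of dihydrocarvone enolates); the carbinol configuration is irrelevant because it is oxidised next, and any C-2 epimer is removed at the stage of 5.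

Step 3
Reactants: 4 (2R,5R)-2-(1-hydroxyethyl)-2-methyl-5-(propan-2-yl)cyclohexan-1-one
Product: 5 (2R,5R)-2-acetyl-2-methyl-5-(propan-2-yl)cyclohexan-1-one
Conditions: DMP (1,1,1-triacetoxy-1,1-dihydro-1,2-benziodoxol-3(1H)-one), CH2Cl2, 23 °C
Reagents that add atoms: none
Why: Periodinane oxidation of the secondary carbinol runs under neutral conditions that should not trigger retro-aldol or retro-Claisen cleavage of the 1,3-dicarbonyl unit, whose central carbon is quaternary.

Step 4
Reactants: 5 (2R,5R)-2-acetyl-2-methyl-5-(propan-2-yl)cyclohexan-1-one; 6 trimethyl 2-phosphonoacrylate (methyl 2-(dimethoxyphosphoryl)prop-2-enoate)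
Product: 9 methyl (7R,10S)-1-oxoeudesm-4-en-15-oate, via lithium enolate 7 (not isolated), via phosphonate carbanion 8 (not isolated)
Conditions: LiN(SiMe3)2 (1.05 equiv), THF, −78 °C; then 6, −78 to 23 °C; then 65 °C
Reagents that add atoms: none
Why: LiN(SiMe3)2 removes a proton from the acetyl methyl (C-2), the enolate adds in a Michael addition to the methylene carbon of 6 (new bond C-2/C-3), and the phosphonate-stabilised carbanion at C-4 then attacks the ring carbonyl C-5 and expels dimethyl phosphate through an oxaphosphetane (intramolecular Horner–Wadsworth–Emmons olefination, new bond C-4/C-5 as C4=C5). The closest known reaction type is the tandem Michael addition/intramolecular Horner–Wadsworth–Emmons cyclohexene annulation of 2-phosphonoacrylates with a nucleophile carrying a carbonyl group four atoms away. Ring A (C-1, C-2, C-3, C-4, C-5, C-10) is closed by 6-exo-trig addition of the carbanion to the C-5 carbonyl. No stereocentre is created because C-4 and C-5 become sp2, and the C-7 and C-10 centres are not epimerisable and are carried through. The step needs site-selective enolisation of the methyl ketone rather than the ring methylene C-6, which kinetic deprotonation at −78 °C of the least hindered protons should secure (C-6 is flanked by the isopropyl-bearing C-7), and olefination of C-5 rather than C-1, which ring size secures because attack on C-1 would give a cyclobutene.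

Step 5
Reactants: 9 methyl (7R,10S)-1-oxoeudesm-4-en-15-oate
Product: 10 methyl (1S,7R,10S)-1-hydroxyeudesm-4-en-15-oate
Conditions: NaBH4, MeOH, −20 to 0 °C
Reagents that add atoms: none
Why: Borohydride 1,2-reduction should take the saturated C-1 ketone and leave the hindered tetrasubstituted enoate, with hydride approaching anti to the adjacent angular methyl so that the new hydroxyl is syn to C-14, as in reductions of angularly methylated octalinediones.

Step 6
Reactants: 10 methyl (1S,7R,10S)-1-hydroxyeudesm-4-en-15-oate
Product: 12 methyl (1S,4S,7S,10S)-1,4-dihydroxyeudesm-5-en-15-oate, via dipotassium dienolate 11 (not isolated)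
Conditions: KN(SiMe3)2 (2.5 equiv), THF, −78 °C; then 2-(benzenesulfonyl)-3-phenyloxaziridine, −78 °C; AcOH quench
Reagents that add atoms: 2-(benzenesulfonyl)-3-phenyloxaziridine O=S(=O)(N1OC1c1ccccc1)c1ccccc1
Why: With O-1 as its alkoxide, the base should remove a γ-proton from C-6 (cis to the ester) to give the extended dienolate, which the N-sulfonyloxaziridine hydroxylates at the α-carbon C-4 (enolate α-hydroxylation with deconjugation) on the face anti to the C-14 methyl that stands perpendicular over the planar dienolate, setting C-4 and moving the alkene to C5=C6.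

Step 7
Reactants: 12 methyl (1S,4S,7S,10S)-1,4-dihydroxyeudesm-5-en-15-oate
Product: 15 methyl (1S,4S,5R,6R,7S,10S)-1,4,6-trihydroxyeudesman-15-oate, via bis(dimethylsilyl) ether 13 (not isolated), via cyclic siloxane 14 (not isolated)
Conditions: HMe2SiCl, Et3N, DMAP (cat.), CH2Cl2, 0 to 23 °C; then Pt2[(CH2=CHSiMe2)2O]3 (cat.), toluene, 60 °C; then KF, KHCO3, 30% H2O2, THF/MeOH, 40 °C
Reagents that add atoms: hydrogen peroxide OO (oxygen of the C-6 hydroxyl); chlorodimethylsilane C[SiH](C)Cl (its silicon stays only in 13 and 14)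
Why: The Si–H of the tertiary allylic O-4 silyl ether should add across C5=C6 in a platinum-catalysed intramolecular 5-endo hydrosilylation that delivers silicon to C-6 and hydrogen to C-5 syn and on the O-4 face (temporary silicon tether), and Tamao–Fleming oxidation then replaces C–Si by C–OH with retention, setting C-5 (H anti to C-14, trans ring fusion) and C-6 (hydroxyl cis to O-4 and to the isopropyl group) while freeing O-1 and O-4.

Step 8
Reactants: 15 methyl (1S,4S,5R,6R,7S,10S)-1,4,6-trihydroxyeudesman-15-oate
Product: 16 (1S,4S,5R,6R,7S,10S)-eudesmane-1,4,6,15-tetrol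
Conditions: LiAlH4, THF, 0 to 23 °C; H2O/NaOH work-up
Reagents that add atoms: none
Why: Hydride reduction of the α-hydroxy methyl ester should give the primary C-15 alcohol without touching any stereocentre.

Step 9
Reactants: 17 (E)-cinnamonitrile
Product: 18 methyl (E)-3-phenylprop-2-enimidate hydrochloride
Conditions: HCl (g), MeOH (1.1 equiv), Et2O, 0 °C
Reagents that add atoms: methanol CO; hydrogen chloride Cl
Why: In the Pinner reaction the protonated nitrile adds methanol to give the imidate salt, and the conjugated (E)-alkene should be too poor an acceptor to add chloride or methanol at 0 °C.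

Step 10
Reactants: 16 (1S,4S,5R,6R,7S,10S)-eudesmane-1,4,6,15-tetrol; 18 methyl (E)-3-phenylprop-2-enimidate hydrochloride
Product: 19 (1S,4S,5R,6R,7S,10S)-eudesmane-1,4,6,15-tetrol 4,6,15-ortho-(E)-cinnamate (target)
Conditions: 18 (1.2 equiv), 4 Å molecular sieves, CH2Cl2/MeCN, 23 °C; then Et3N
Reagents that add atoms: none
Why: Alcoholysis of the imidate salt (Pinner orthoester synthesis) by the C-15, C-4 and C-6 hydroxyls, which the trans-decalin holds within reach of one carbon, should give the 2,7,8-trioxabicyclo[3.2.1]octane orthoester with loss of ammonium chloride and methanol, the cage fixing the configuration of the orthoester carbon while the remote equatorial C-1 hydroxyl cannot join it and stays free.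

Compound list
1 | (R)-(−)-carvone, (5R)-2-methyl-5-(prop-1-en-2-yl)cyclohex-2-en-1-one | CC1=CC[C@H](CC1=O)C(C)=C | starting material
2 | (5R)-2-methyl-5-(propan-2-yl)cyclohex-2-en-1-one | CC1=CC[C@H](CC1=O)C(C)C | intermediate
3 | lithium (5R)-2-methyl-5-(propan-2-yl)cyclohex-1-en-1-olate | CC(C)[C@@H]1CCC(C)=C(O[Li])C1 | intermediate
4 | (2R,5R)-2-(1-hydroxyethyl)-2-methyl-5-(propan-2-yl)cyclohexan-1-one, carbinol epimers | CC(C)[C@@H]1CC[C@](C)(C(C)O)C(=O)C1 | intermediate
5 | (2R,5R)-2-acetyl-2-methyl-5-(propan-2-yl)cyclohexan-1-one (acetyl cis, methyl trans to isopropyl) | CC(C)[C@@H]1CC[C@](C)(C(C)=O)C(=O)C1 | intermediate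
6 | trimethyl 2-phosphonoacrylate, methyl 2-(dimethoxyphosphoryl)prop-2-enoate | COC(=O)C(=C)P(=O)(OC)OC | starting material
7 | lithium 1-[(1R,4R)-1-methyl-2-oxo-4-(propan-2-yl)cyclohexyl]ethen-1-olate | CC(C)[C@@H]1CC[C@](C)(C(=C)O[Li])C(=O)C1 | intermediate
8 | lithium salt (C-2 carbanion, drawn as ester enolate) of methyl 2-(dimethoxyphosphoryl)-5-[(1R,4R)-1-methyl-2-oxo-4-(propan-2-yl)cyclohexyl]-5-oxopentanoate | CC(C)[C@@H]1CC[C@](C)(C(=O)CCC(=C(OC)O[Li])P(=O)(OC)OC)C(=O)C1 | intermediate
9 | methyl (7R,10S)-1-oxoeudesm-4-en-15-oate | CC(C)[C@@H]1CC[C@]2(C)C(=O)CCC(C(=O)OC)=C2C1 | intermediate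
10 | methyl (1S,7R,10S)-1-hydroxyeudesm-4-en-15-oate (hydroxyl syn to C-14) | CC(C)[C@@H]1CC[C@]2(C)[C@@H](O)CCC(C(=O)OC)=C2C1 | intermediate
11 | dipotassium salt of 10: C-1 alkoxide and C-15/C-4/C-5/C-6 dienolate | CC(C)[C@@H]1CC[C@]2(C)[C@@H](O[K])CCC(=C(OC)O[K])C2=C1 | intermediate
12 | methyl (1S,4S,7S,10S)-1,4-dihydroxyeudesm-5-en-15-oate (O-4 anti, ester syn to C-14) | CC(C)[C@@H]1CC[C@]2(C)[C@@H](O)CC[C@@](O)(C(=O)OC)C2=C1 | intermediate
13 | methyl (1S,4S,7S,10S)-1,4-bis[(dimethylsilyl)oxy]eudesm-5-en-15-oate | CC(C)[C@@H]1CC[C@]2(C)[C@@H](O[SiH](C)C)CC[C@@](O[SiH](C)C)(C(=O)OC)C2=C1 | intermediate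
14 | cyclic siloxane of 13: O-4 and C-6 bridged by SiMe2 (1-oxa-2-silacyclopentane), H-5 and the C-6–Si bond on the O-4 face, O-1 still a dimethylsilyl ether | CC(C)[C@@H]1CC[C@]2(C)[C@@H](O[SiH](C)C)CC[C@]3(C(=O)OC)O[Si](C)(C)[C@H]1[C@@H]23 | intermediate
15 | methyl (1S,4S,5R,6R,7S,10S)-1,4,6-trihydroxyeudesman-15-oate | CC(C)[C@@H]1CC[C@]2(C)[C@@H](O)CC[C@@](O)(C(=O)OC)[C@H]2[C@@H]1O | intermediate
16 | (1S,4S,5R,6R,7S,10S)-eudesmane-1,4,6,15-tetrol | CC(C)[C@@H]1CC[C@]2(C)[C@@H](O)CC[C@@](O)(CO)[C@H]2[C@@H]1O | intermediate
17 | (E)-cinnamonitrile | N#C/C=C/c1ccccc1 | starting material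
18 | methyl (E)-3-phenylprop-2-enimidate hydrochloride | COC(=N)/C=C/c1ccccc1.Cl | intermediate
19 | (1S,4S,5R,6R,7S,10S)-eudesmane-1,4,6,15-tetrol 4,6,15-ortho-(E)-cinnamate (CNP0190302.1) | CC(C)[C@@H]1CC[C@@]2(C)[C@@H]3[C@@H]1O[C@]1(/C=C/c4ccccc4)OC[C@@]3(CC[C@@H]2O)O1 | target

Total step count: 10 (steps 1–8 linear, step 9 a one-step branch, step 10 convergent). Longest linear sequence: 9 steps (steps 1–8 and 10).

Steps most likely to fail

Risk 1, step 4. The intramolecular olefination of the hindered C-5 ketone (next to quaternary C-10, giving a tetrasubstituted alkene) may lag, so that retro-Michael loss or anionic oligomerisation of the acceptor takes over, and some deprotonation may occur at C-6. The fallback sets out from 5 and builds the same ring by alkylation and enamine aldol condensation. Enolate 7 is alkylated with 2-(2-bromoethyl)-1,3-dioxolane (NaI, DMPU, THF) to the keto acetal (2R,5R)-2-[4-(1,3-dioxolan-2-yl)butanoyl]-2-methyl-5-(propan-2-yl)cyclohexan-1-one F1. Aqueous HCl/THF frees the keto aldehyde 5-[(1R,4R)-1-methyl-2-oxo-4-(propan-2-yl)cyclohexyl]-5-oxopentanal F2. Pyrrolidine/AcOH in hot benzene then closes ring A by condensation of the aldehyde enamine with the C-5 ketone (six is the only accessible ring size) to the enal (7R,10S)-1-oxoeudesm-4-en-15-al F3. Oxidation with NaClO2/NaH2PO4/2-methylbut-2-ene gives the acid (7R,10S)-1-oxoeudesm-4-en-15-oic acid F4, and Me3SiCHN2 in MeOH/toluene returns to the route at 9.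

Risk 2, step 7. The 5-endo delivery of silicon to a trisubstituted, ring-fusion alkene next to the isopropyl group may be slow, so that alkene isomerisation or intermolecular Si–H addition competes.

Risk 3, step 6. Oxygen transfer may occur partly at the γ-carbon C-6, γ-deprotonation of the tetrasubstituted enoate may be incomplete, or the sulfonimine by-product may capture the enolate.

Further compounds
F1 | step 4 | (2R,5R)-2-[4-(1,3-dioxolan-2-yl)butanoyl]-2-methyl-5-(propan-2-yl)cyclohexan-1-one | CC(C)[C@@H]1CC[C@](C)(C(=O)CCCC2OCCO2)C(=O)C1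
F2 | step 4 | 5-[(1R,4R)-1-methyl-2-oxo-4-(propan-2-yl)cyclohexyl]-5-oxopentanal | CC(C)[C@@H]1CC[C@](C)(C(=O)CCCC=O)C(=O)C1
F3 | step 4 | (7R,10S)-1-oxoeudesm-4-en-15-al | CC(C)[C@@H]1CC[C@]2(C)C(=O)CCC(C=O)=C2C1
F4 | step 4 | (7R,10S)-1-oxoeudesm-4-en-15-oic acid | CC(C)[C@@H]1CC[C@]2(C)C(=O)CCC(C(=O)O)=C2C1
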